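(The readings were computed with constants of no real substance; scatter was added.)

Watch the clock first: the question is where this flask stands after 2.0 h at one temperature, with solid X going into solution and L turning it into E.

common to all: X 0.050 M

| flask | L | remark | time |
|---|---|---|---|
| dusk | 0.0475 M | the very flask that is asked about, followed so far |  |
| dawn | 0.071 M | run made earlier |  |
| flask | 0.0475 M |  | 2.0 h |

- the E standing at 2.0 h, as a percentage of the X charged
- the change that raises the amount of E at 2.0 h, in percent of the X charged most ("none" if none brings more than 2 percentage points) (eta / theta / gamma / none)
- amount of E at 2.0 h, in percent of the X charged, after theta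

- eta: doubling the amount of L, all else as stated
- theta: doubling the solubility of X, all else as stated
- gamma: doubling the dissolution coefficient of X, all else as stated

- X is a solid; its amount is given per volume of the solution
- at the start none of X is in solution

| run | time / min | E / % | X / % |
|---|---|---|---|
| dusk | 8.00 | 6.4 | 92.2 |
| dusk | 20.0 | 16.4 | 82.2 |
| dusk | 40.0 | 33.1 | 64.7 |
| dusk | 60.0 | 49.8 | 47.0 |
| dawn | 10.0 | 8.1 | 92.0 |
| dawn | 20.0 | 17.3 | 82.2 |
| dawn | 50.0 | 43.7 | 56.0 |
| dawn | 120 | 98.8 | 0 |

(standard deviation of a reading: 1 percentage point)

Read the X columns against each other. At 20.0 min dusk shows 82.2 % and dawn 82.2 %, although dawn holds more L, 0.071 M against 0.0475 M. So take dissolving as the rate-limiting step and treat the reaction of dissolved X with L as quick.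

Now read down the dusk X column. Its nearly straight fall gives a reading of the dissolving pace, 0.0261 M h⁻¹, the amount of X entering solution per hour.

Set E beside X. At 60.0 min in dusk the two leave 3.20 % of the charge unaccounted for, which is a reading of the dissolved stock, so E trails the pace closely.

Divide the charges by the pace. At that pace I reckon the solid clears at 115 min, and an amount of X equal to the L charge has entered solution by 109 min. That leaves 10.7 min before the end. With one L per E, the L charge caps E at 95.0 %. Take one gap off the cap: my figure is 91.8 %.

Doubling L lifts that cap, while doubling the solubility or the coefficient should double the pace and bring E just under the same cap. So choose eta.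

The forecast gave 89 % (85 % to 93 %), lower than my figure, with 94.4 % after theta and eta as best, on the ground that “dissolution at a nearly fixed rate limits the process”.

The flask gives 91.1 %. The best change is eta, worth 8.9 percentage points against 3.5 points for theta, and E stands at 94.6 % after theta.

    Z ⇌ Q, settled at all times (K = 1.00)
    L + Q → E (k = 29.0 M⁻¹ min⁻¹)
    X ⇌ Z, rate k3*(cs3 - [Z]) while solid is left; crystals form when [Z] > cs3 (solubility = 19.0 mM, k = 0.0240 min⁻¹)

In this flask Q lasted a half-life of 1.0 min against L at 0.935 h, far shorter than the 109 min of feeding, and it stood at 1.31 % at 1.00 h. At 2.00 h the half-life of L by this step is 10.8 min, about the margin of 10.7 min, with L at 4.06 % of its charge and E at 91.1 %. Hold the same pace for the flask charged with 0.085 M of X: it leaves 38.6 % of that charge undissolved at 2.0 h, and that flask shows 38.8 % as solid X.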